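## Retrosynthetic overview

- Target 26 is a (2R)-flavanone; the last step frees the three phenols of tris-MOM flavanone 25.
- Ring C is cut at O1–C8a and C4–C4a: 25 comes from aryne 22 (ring A with a C4a≡C8a triple bond, generated from silyl triflate 10) and β-silyloxy amide 20 (the O1–C2–C3–C4 chain carrying ring B and the C2 stereocenter).
- Enabling feature: O1 and the C4 carbonyl are 1,3 on the chain and sit on the adjacent ring A carbons C8a and C4a, and the C5 oxygen ortho to C4a polarises the aryne so that O1 adds at C8a and the C4a carbanion closes on C4. Fluoride unmasks both partners.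
- 10 comes from 5-chlorobenzene-1,3-diol (steps 1–5; ring A keeps a mirror plane until step 4). 20 comes from 4-iodophenol (steps 6–11), with C2 set by asymmetric transfer hydrogenation of β-keto amide 18.
- Ring order: rings A and B are bought as benzenes; ring C is the only ring formed (step 12).

Key step: step 12

Remark: by the CIP rules (O1 > C1' > C3 > H) the drawn C2 is (R); the sense of step 10 is assigned by analogy with aryl alkyl ketones, for which the (R,R) catalyst gives the (R) carbinol.

## Route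

Step 1
Reactants: 1 5-chlorobenzene-1,3-diol
Product: 2 1-chloro-3,5-bis(methoxymethoxy)benzene
Conditions: NaH, MOMCl, DMF, 0 °C → rt
Reagents that add atoms: chloromethyl methyl ether (MOMCl), COCCl
Why: Double Williamson-type O-alkylation of the phenoxides; the MOM ethers later direct the lithiation, are inert to fluoride and base, and leave under mild acid.

Step 2
Reactants: 2 1-chloro-3,5-bis(methoxymethoxy)benzene; 3 prenyl bromide (1-bromo-3-methylbut-2-ene)
Product: 5 5-chloro-1,3-bis(methoxymethoxy)-2-(3-methylbut-2-en-1-yl)benzene, via aryllithium 4 (not isolated)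
Conditions: n-BuLi, THF, −20 °C; then 3, −78 °C → rt
Reagents that add atoms: none
Why: Directed ortho-metalation takes place at the carbon flanked by the two OMOM groups (cooperative directors, while the aryl chloride does not exchange with n-BuLi), and the aryllithium is alkylated by the primary allylic bromide in an SN2 reaction.

Step 3
Reactants: 5 5-chloro-1,3-bis(methoxymethoxy)-2-(3-methylbut-2-en-1-yl)benzene
Product: 6 3,5-bis(methoxymethoxy)-4-(3-methylbut-2-en-1-yl)phenol
Conditions: Pd2(dba)3 (cat.), Me4tBuXPhos (cat.), KOH, 1,4-dioxane/H2O, 100 °C; then aq. HCl to pH 6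
Reagents that add atoms: potassium hydroxide, [K+].[OH-]
Why: Palladium-catalysed hydroxylation of an aryl chloride with hydroxide (Buchwald–Hartwig-type C–O coupling), in which zerovalent palladium inserts into the C–Cl bond; MOM ethers and the trisubstituted alkene are stable to aqueous base.

Step 4
Reactants: 6 3,5-bis(methoxymethoxy)-4-(3-methylbut-2-en-1-yl)phenol
Product: 7 2-bromo-3,5-bis(methoxymethoxy)-4-(3-methylbut-2-en-1-yl)phenol
Conditions: NBS (1.0 equiv), CH2Cl2, −78 °C
Reagents that add atoms: N-bromosuccinimide, O=C1CCC(=O)N1Br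
Why: Electrophilic aromatic bromination ortho to the free hydroxyl, where the para position is blocked by the prenyl group, the two ortho positions are equivalent through the mirror plane of 6, and the phenol ring should react much faster than the trisubstituted alkene at low temperature.

Step 5
Reactants: 7 2-bromo-3,5-bis(methoxymethoxy)-4-(3-methylbut-2-en-1-yl)phenol
Product: 10 3,5-bis(methoxymethoxy)-4-(3-methylbut-2-en-1-yl)-2-(trimethylsilyl)phenyl trifluoromethanesulfonate, via silyl ether 8 (not isolated), via lithium phenolate 9 (not isolated)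
Conditions: HMDS, THF, 65 °C, evaporate; n-BuLi, THF, −100 °C; Tf2O, −100 °C → rt
Reagents that add atoms: hexamethyldisilazane, C[Si](C)(C)N[Si](C)(C)C; trifluoromethanesulfonic anhydride, O=S(=O)(OS(=O)(=O)C(F)(F)F)C(F)(F)F
Why: O-silylation, bromine–lithium exchange with 1,3 oxygen-to-carbon silyl shift (retro-Brook rearrangement) and O-triflation of the phenolate form the standard one-pot entry to ortho-silylaryl triflate aryne precursors from ortho-bromophenols.

Step 6
Reactants: 11 4-iodophenol; 3 prenyl bromide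
Product: 12 4-iodo-2,6-bis(3-methylbut-2-en-1-yl)phenol
Conditions: NaH (2.2 equiv), 3 (2.2 equiv), toluene, rt
Reagents that add atoms: none
Why: ortho-Selective C-allylation of a sodium phenoxide as a contact ion pair in non-polar toluene (C- instead of O-alkylation, para position blocked by iodine), run twice in the same flask, a known way to 2,6-diprenyl-4-halophenols.

Step 7
Reactants: 12 4-iodo-2,6-bis(3-methylbut-2-en-1-yl)phenol
Product: 13 5-iodo-2-(methoxymethoxy)-1,3-bis(3-methylbut-2-en-1-yl)benzene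
Conditions: NaH, MOMCl, THF/DMF, 0 °C → rt
Reagents that add atoms: chloromethyl methyl ether (MOMCl), COCCl
Why: Williamson-type O-alkylation of the hindered sodium phenoxide with the small, reactive MOMCl.

Step 8
Reactants: 13 5-iodo-2-(methoxymethoxy)-1,3-bis(3-methylbut-2-en-1-yl)benzene
Product: 15 methyl 4-(methoxymethoxy)-3,5-bis(3-methylbut-2-en-1-yl)benzoate, via arylmagnesium chloride 14 (not isolated)
Conditions: iPrMgCl·LiCl, THF, 0 °C → rt; then added to ClCO2Me, THF, −40 °C
Reagents that add atoms: methyl chloroformate, COC(=O)Cl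
Why: Iodine–magnesium exchange with the turbo-Grignard reagent followed by acylation of the arylmagnesium species with a chloroformate (inverse addition to suppress double addition).

Step 9
Reactants: 15 methyl 4-(methoxymethoxy)-3,5-bis(3-methylbut-2-en-1-yl)benzoate; 16 4-acetylmorpholine
Product: 18 1-[4-(methoxymethoxy)-3,5-bis(3-methylbut-2-en-1-yl)phenyl]-3-(morpholin-4-yl)propane-1,3-dione, via lithium enolate 17 (not isolated)
Conditions: LiN(iPr)2 (2.2 equiv), 16 (2.2 equiv), THF, −78 °C; then 15, −78 → 0 °C; aq. HCl (1 M) to pH 5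
Reagents that add atoms: none
Why: Crossed Claisen condensation of an amide enolate with a non-enolisable aryl ester, driven by deprotonation of the β-keto amide by the second equivalent of enolate.

Step 10
Reactants: 18 1-[4-(methoxymethoxy)-3,5-bis(3-methylbut-2-en-1-yl)phenyl]-3-(morpholin-4-yl)propane-1,3-dione
Product: 19 (3R)-3-hydroxy-3-[4-(methoxymethoxy)-3,5-bis(3-methylbut-2-en-1-yl)phenyl]-1-(morpholin-4-yl)propan-1-one
Conditions: RuCl[(R,R)-TsDPEN](p-cymene) (1 mol %), HCO2H/Et3N (5:2), EtOAc, 40 °C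
Reagents that add atoms: none
Why: Noyori–Ikariya asymmetric transfer hydrogenation, in which the (R,R)-TsDPEN ruthenium hydride delivers hydride through the CH/π-controlled six-membered transition state to the face that gives the (R) benzylic carbinol (same sense as for acetophenone), setting C2 of the target; isolated alkenes are not reduced.

Step 11
Reactants: 19 (3R)-3-hydroxy-3-[4-(methoxymethoxy)-3,5-bis(3-methylbut-2-en-1-yl)phenyl]-1-(morpholin-4-yl)propan-1-one
Product: 20 (3R)-3-[4-(methoxymethoxy)-3,5-bis(3-methylbut-2-en-1-yl)phenyl]-1-(morpholin-4-yl)-3-[(trimethylsilyl)oxy]propan-1-one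
Conditions: TMSCl, imidazole, CH2Cl2, 0 °C
Reagents that add atoms: chlorotrimethylsilane, C[Si](C)(C)Cl
Why: Silylation of the secondary alcohol; the labile TMS ether replaces the O–H proton by a fluoride-cleavable group.

Step 12
Reactants: 20 (3R)-3-[4-(methoxymethoxy)-3,5-bis(3-methylbut-2-en-1-yl)phenyl]-1-(morpholin-4-yl)-3-[(trimethylsilyl)oxy]propan-1-one; 10 3,5-bis(methoxymethoxy)-4-(3-methylbut-2-en-1-yl)-2-(trimethylsilyl)phenyl trifluoromethanesulfonate
Product: 25 (2R)-5,7-bis(methoxymethoxy)-2-[4-(methoxymethoxy)-3,5-bis(3-methylbut-2-en-1-yl)phenyl]-6-(3-methylbut-2-en-1-yl)-2,3-dihydro-4H-chromen-4-one, via cesium alkoxide 21 (not isolated), via aryne 22 (not isolated), via aryl cesium 23 (not isolated), via hemiaminal alkoxide 24 (not isolated)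
Conditions: CsF (3.5 equiv), 18-crown-6, THF, 0 °C → rt, slow addition of 10 (1.3 equiv); then AcOH, H2O
Reagents that add atoms: none
Why: Proposed new method: fluoride cleaves the O–SiMe3 bond of 20 to the naked cesium alkoxide 21 and, more slowly, converts 10 by 1,2-elimination into aryne 22; the alkoxide oxygen adds to the aryne carbon remote from the C5 OMOM group (future C8a), which puts the aryl anion 23 at C4a, where it adds to the morpholine amide carbonyl to give hemiaminal alkoxide 24, and acetic acid then releases morpholine and the C4 ketone. The closest known reaction types are the fluoride-triggered annulation of arynes with salicylate esters to xanthones and aryne insertion into acyl σ-bonds; an aliphatic β-silyloxy amide has not been used in this way. Ring C closes by 6-exo-trig addition of the C4a carbanion to the amide C=O, after intermolecular formation of the C8a–O1 bond. No stereocenter is created: C2 comes from step 10 and is retained because none of its bonds is touched and because the carbonyl stays masked as 24 until the acidic quench, which blocks base-induced retro-oxa-Michael opening of the flavanone. The step needs regioselective aryne addition, secured by the inductively withdrawing C5 oxygen that distorts the aryne and stabilises negative charge at C4a (3-alkoxyaryne rule), and ring closure in preference to protonation, secured by the aprotic medium in which the silyl ether replaces the O–H and the amide α-protons are only weakly acidic. The tertiary amide also resists retro-aldol cleavage and intermolecular acyl transfer of alkoxide 21 while it waits for the aryne.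

Step 13
Reactants: 25 (2R)-5,7-bis(methoxymethoxy)-2-[4-(methoxymethoxy)-3,5-bis(3-methylbut-2-en-1-yl)phenyl]-6-(3-methylbut-2-en-1-yl)-2,3-dihydro-4H-chromen-4-one
Product: 26 (2R)-5,7-dihydroxy-2-[4-hydroxy-3,5-bis(3-methylbut-2-en-1-yl)phenyl]-6-(3-methylbut-2-en-1-yl)-2,3-dihydro-4H-chromen-4-one
Conditions: HCl (3 M aq.), MeOH, 40 °C
Reagents that add atoms: none
Why: Acid-catalysed acetal exchange of the three MOM ethers with methanol; the C2–O1 bond and the prenyl groups should survive mild acid, and C2 is not epimerisable under acidic conditions that do not open ring C.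

## Compound list

1 | 5-chlorobenzene-1,3-diol | Oc1cc(O)cc(Cl)c1 | starting material
2 | 1-chloro-3,5-bis(methoxymethoxy)benzene | COCOc1cc(Cl)cc(OCOC)c1 | intermediate
3 | prenyl bromide (1-bromo-3-methylbut-2-ene) | CC(C)=CCBr | starting material
4 | [4-chloro-2,6-bis(methoxymethoxy)phenyl]lithium | [Li]c1c(OCOC)cc(Cl)cc1OCOC | intermediate
5 | 5-chloro-1,3-bis(methoxymethoxy)-2-(3-methylbut-2-en-1-yl)benzene | COCOc1cc(Cl)cc(OCOC)c1CC=C(C)C | intermediate
6 | 3,5-bis(methoxymethoxy)-4-(3-methylbut-2-en-1-yl)phenol | Oc1cc(OCOC)c(CC=C(C)C)c(OCOC)c1 | intermediate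
7 | 2-bromo-3,5-bis(methoxymethoxy)-4-(3-methylbut-2-en-1-yl)phenol | Oc1cc(OCOC)c(CC=C(C)C)c(OCOC)c1Br | intermediate
8 | [2-bromo-3,5-bis(methoxymethoxy)-4-(3-methylbut-2-en-1-yl)phenoxy]trimethylsilane | C[Si](C)(C)Oc1cc(OCOC)c(CC=C(C)C)c(OCOC)c1Br | intermediate
9 | lithium 3,5-bis(methoxymethoxy)-4-(3-methylbut-2-en-1-yl)-2-(trimethylsilyl)phenolate | [Li+].[O-]c1cc(OCOC)c(CC=C(C)C)c(OCOC)c1[Si](C)(C)C | intermediate
10 | 3,5-bis(methoxymethoxy)-4-(3-methylbut-2-en-1-yl)-2-(trimethylsilyl)phenyl trifluoromethanesulfonate | C[Si](C)(C)c1c(OS(=O)(=O)C(F)(F)F)cc(OCOC)c(CC=C(C)C)c1OCOC | intermediate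
11 | 4-iodophenol | Oc1ccc(I)cc1 | starting material
12 | 4-iodo-2,6-bis(3-methylbut-2-en-1-yl)phenol | CC(C)=CCc1cc(I)cc(CC=C(C)C)c1O | intermediate
13 | 5-iodo-2-(methoxymethoxy)-1,3-bis(3-methylbut-2-en-1-yl)benzene | COCOc1c(CC=C(C)C)cc(I)cc1CC=C(C)C | intermediate
14 | [4-(methoxymethoxy)-3,5-bis(3-methylbut-2-en-1-yl)phenyl]magnesium chloride | COCOc1c(CC=C(C)C)cc([Mg]Cl)cc1CC=C(C)C | intermediate
15 | methyl 4-(methoxymethoxy)-3,5-bis(3-methylbut-2-en-1-yl)benzoate | COCOc1c(CC=C(C)C)cc(C(=O)OC)cc1CC=C(C)C | intermediate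
16 | 4-acetylmorpholine | CC(=O)N1CCOCC1 | starting material
17 | lithium 1-(morpholin-4-yl)ethen-1-olate | [Li]OC(=C)N1CCOCC1 | intermediate
18 | 1-[4-(methoxymethoxy)-3,5-bis(3-methylbut-2-en-1-yl)phenyl]-3-(morpholin-4-yl)propane-1,3-dione | COCOc1c(CC=C(C)C)cc(C(=O)CC(=O)N2CCOCC2)cc1CC=C(C)C | intermediate
19 | (3R)-3-hydroxy-3-[4-(methoxymethoxy)-3,5-bis(3-methylbut-2-en-1-yl)phenyl]-1-(morpholin-4-yl)propan-1-one | COCOc1c(CC=C(C)C)cc([C@H](O)CC(=O)N2CCOCC2)cc1CC=C(C)C | intermediate
20 | (3R)-3-[4-(methoxymethoxy)-3,5-bis(3-methylbut-2-en-1-yl)phenyl]-1-(morpholin-4-yl)-3-[(trimethylsilyl)oxy]propan-1-one | COCOc1c(CC=C(C)C)cc([C@H](O[Si](C)(C)C)CC(=O)N2CCOCC2)cc1CC=C(C)C | intermediate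
21 | cesium (1R)-1-[4-(methoxymethoxy)-3,5-bis(3-methylbut-2-en-1-yl)phenyl]-3-(morpholin-4-yl)-3-oxopropan-1-olate | [Cs+].COCOc1c(CC=C(C)C)cc([C@H]([O-])CC(=O)N2CCOCC2)cc1CC=C(C)C | intermediate
22 | 3,5-bis(methoxymethoxy)-4-(3-methylbut-2-en-1-yl)benzyne (1,2-didehydrobenzene) | COCOC1=CC#CC(OCOC)=C1CC=C(C)C | intermediate
23 | {2-[(1R)-1-[4-(methoxymethoxy)-3,5-bis(3-methylbut-2-en-1-yl)phenyl]-3-(morpholin-4-yl)-3-oxopropoxy]-4,6-bis(methoxymethoxy)-5-(3-methylbut-2-en-1-yl)phenyl}cesium | [Cs]c1c(O[C@H](CC(=O)N2CCOCC2)c2cc(CC=C(C)C)c(OCOC)c(CC=C(C)C)c2)cc(OCOC)c(CC=C(C)C)c1OCOC | intermediate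
24 | cesium (2R)-5,7-bis(methoxymethoxy)-2-[4-(methoxymethoxy)-3,5-bis(3-methylbut-2-en-1-yl)phenyl]-6-(3-methylbut-2-en-1-yl)-4-(morpholin-4-yl)chroman-4-olate (C4 configuration undefined, lost on collapse) | [Cs+].COCOc1c(CC=C(C)C)cc([C@H]2CC([O-])(N4CCOCC4)c3c(cc(OCOC)c(CC=C(C)C)c3OCOC)O2)cc1CC=C(C)C | intermediate
25 | (2R)-5,7-bis(methoxymethoxy)-2-[4-(methoxymethoxy)-3,5-bis(3-methylbut-2-en-1-yl)phenyl]-6-(3-methylbut-2-en-1-yl)-2,3-dihydro-4H-chromen-4-one | COCOc1c(CC=C(C)C)cc([C@H]2CC(=O)c3c(cc(OCOC)c(CC=C(C)C)c3OCOC)O2)cc1CC=C(C)C | intermediate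
26 | (2R)-5,7-dihydroxy-2-[4-hydroxy-3,5-bis(3-methylbut-2-en-1-yl)phenyl]-6-(3-methylbut-2-en-1-yl)-2,3-dihydro-4H-chromen-4-one | CC(C)=CCc1cc([C@H]2CC(=O)c3c(cc(O)c(CC=C(C)C)c3O)O2)cc(CC=C(C)C)c1O | target

## Step count and risks

Total step count: 13. Longest linear sequence: 8 steps (steps 6–13, from 4-iodophenol).

Steps most likely to fail:

1. Step 12 (proposed new method). The aryl anion may capture a proton before it closes on the amide, the alkoxide may add at the wrong aryne carbon, or the aryne may be consumed by ene reaction with prenyl groups. The fallback uses known chemistry; it sets out from β-keto amide 18 and bromophenol 7 and comes back to the route at 25. 18 would be reduced with RuCl[(S,S)-TsDPEN](p-cymene), HCO2H/Et3N to the (3S)-hydroxy amide F1. Mitsunobu etherification of F1 with 7 (PPh3, DIAD, toluene, 0 °C) should give, with inversion, the (R)-aryl ether F2. n-BuLi in THF at −100 °C should effect bromine–lithium exchange to the aryllithium F3, which should close onto the morpholine amide (Parham cyclization) to the lithium hemiaminal alkoxide F4. Quenching with aqueous acetic acid would release 25.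

2. Step 4. Over-bromination at the second ortho position, or electrophilic attack of the brominating agent on the prenyl double bond, may compete. The fallback avoids electrophilic halogenation; it sets out from phenol 6 and comes back to the route at 10. 6 with iPrNCO and Et3N (cat.) in CH2Cl2 should give the isopropylcarbamate F5. TBSOTf and TMEDA in Et2O would silylate nitrogen in the flask to the N-silyl carbamate F6. Carbamate-directed ortho-lithiation (n-BuLi, TMEDA, −78 °C), quench with TMSCl and aqueous NaHSO4 work-up should give the ortho-silyl carbamate F7. Et2NH and DBU in MeCN at 40 °C would cleave the carbamate to the ortho-silyl phenol F8, and PhNTf2 added to the same flask would convert it into 10.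

3. Step 13. Acid-induced cyclisation of a prenyl group onto a neighbouring free phenol (chroman formation) may occur before the hindered 4'-MOM group has left. The fallback removes the acetals without free Brønsted acid; it sets out from 25 and comes back to the route at 26. TMSOTf and 2,2'-bipyridyl in CH2Cl2 at 0 °C should convert the three aryl MOM ethers into the tris(trimethylsilyl) ether F9, and H2O/THF at rt would then hydrolyse F9 to 26.

## Further compounds

F1 | step 12 | (3S)-3-hydroxy-3-[4-(methoxymethoxy)-3,5-bis(3-methylbut-2-en-1-yl)phenyl]-1-(morpholin-4-yl)propan-1-one | COCOc1c(CC=C(C)C)cc([C@@H](O)CC(=O)N2CCOCC2)cc1CC=C(C)C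
F2 | step 12 | (3R)-3-[2-bromo-3,5-bis(methoxymethoxy)-4-(3-methylbut-2-en-1-yl)phenoxy]-3-[4-(methoxymethoxy)-3,5-bis(3-methylbut-2-en-1-yl)phenyl]-1-(morpholin-4-yl)propan-1-one | Brc1c(O[C@H](CC(=O)N2CCOCC2)c2cc(CC=C(C)C)c(OCOC)c(CC=C(C)C)c2)cc(OCOC)c(CC=C(C)C)c1OCOC
F3 | step 12 | {2-[(1R)-1-[4-(methoxymethoxy)-3,5-bis(3-methylbut-2-en-1-yl)phenyl]-3-(morpholin-4-yl)-3-oxopropoxy]-4,6-bis(methoxymethoxy)-5-(3-methylbut-2-en-1-yl)phenyl}lithium | [Li]c1c(O[C@H](CC(=O)N2CCOCC2)c2cc(CC=C(C)C)c(OCOC)c(CC=C(C)C)c2)cc(OCOC)c(CC=C(C)C)c1OCOC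
F4 | step 12 | lithium (2R)-5,7-bis(methoxymethoxy)-2-[4-(methoxymethoxy)-3,5-bis(3-methylbut-2-en-1-yl)phenyl]-6-(3-methylbut-2-en-1-yl)-4-(morpholin-4-yl)chroman-4-olate | [Li+].COCOc1c(CC=C(C)C)cc([C@H]2CC([O-])(N4CCOCC4)c3c(cc(OCOC)c(CC=C(C)C)c3OCOC)O2)cc1CC=C(C)C
F5 | step 4 | 3,5-bis(methoxymethoxy)-4-(3-methylbut-2-en-1-yl)phenyl N-(propan-2-yl)carbamate | CC(C)NC(=O)Oc1cc(OCOC)c(CC=C(C)C)c(OCOC)c1
F6 | step 4 | 3,5-bis(methoxymethoxy)-4-(3-methylbut-2-en-1-yl)phenyl N-[tert-butyl(dimethyl)silyl]-N-(propan-2-yl)carbamate | CC(C)N([Si](C)(C)C(C)(C)C)C(=O)Oc1cc(OCOC)c(CC=C(C)C)c(OCOC)c1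
F7 | step 4 | 3,5-bis(methoxymethoxy)-4-(3-methylbut-2-en-1-yl)-2-(trimethylsilyl)phenyl N-(propan-2-yl)carbamate | CC(C)NC(=O)Oc1cc(OCOC)c(CC=C(C)C)c(OCOC)c1[Si](C)(C)C
F8 | step 4 | 3,5-bis(methoxymethoxy)-4-(3-methylbut-2-en-1-yl)-2-(trimethylsilyl)phenol | Oc1cc(OCOC)c(CC=C(C)C)c(OCOC)c1[Si](C)(C)C
F9 | step 13 | (2R)-2-{3,5-bis(3-methylbut-2-en-1-yl)-4-[(trimethylsilyl)oxy]phenyl}-6-(3-methylbut-2-en-1-yl)-5,7-bis[(trimethylsilyl)oxy]-2,3-dihydro-4H-chromen-4-one | C[Si](C)(C)Oc1c(CC=C(C)C)cc([C@H]2CC(=O)c3c(cc(O[Si](C)(C)C)c(CC=C(C)C)c3O[Si](C)(C)C)O2)cc1CC=C(C)C
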